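Leave dusk, spring, winter, midnight and dawn closed and stirred until 12 min. Each holds substrate and partner, and target appears after a lag.

the same everywhere: partner 0.275 M

| charge | substrate | remark | time |
|---|---|---|---|
| larch | 0.18 M | run made earlier |  |
| maple | 3 M | run made earlier |  |
| dusk | 0.12 M |  | 12 min |
| spring | 0.25 M |  | 12 min |
| winter | 0.50 M |  | 12 min |
| midnight | 1.0 M |  | 12 min |
| dawn | 2.0 M |  | 12 min |

| run | time / min | target / % |
|---|---|---|
| larch | 0.417 | 1.1 |
| larch | 1.33 | 14.2 |
| larch | 2.00 | 23.9 |
| larch | 3.00 | 26.8 |
| larch | 5.00 | 24.2 |
| larch | 6.00 | 21.1 |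
| maple | 1.00 | 1.6 |
| maple | 2.00 | 2.3 |
| maple | 3.00 | 4.2 |
| maple | 4.00 | 2.9 |
| maple | 5.00 | 4.0 |
| maple | 6.00 | 3.2 |

(readings scatter by 1 percentage point)

- "hardly changes" means that all values lie within two and a half points (for a concentration: within two and a half percent of the largest)

- [target] at the end for dusk, spring, winter, midnight, dawn, in this order
- how that number moves from the first to the last of them (falls, then rises / rises, then falls / falls all the way / hardly changes / rises all the way)

Larch reads a peak of 26.8 % of its charge at 3.00 min, then 21.1 % at 6.00 min, so target is lost once made. Maple reads 3.58 % on average from 3.00 min on. The share slope, the change in the common logarithm of the target share of the charge per decade of substrate charge, reads −0.716 between that peak and that level. A slope of zero is a constant share, and a slope of minus 1 is a constant amount of target.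

My own reckoning runs from maple's level along this slope, then applies larch's loss. Larch kept 78.7 % of its peak over 3.00 min, and the same loss repeated from that peak up to 12 min, a span of 9.00 min, keeps 48.8 %. Target at 12 min should then stand as follows:

| Flask | Target share of charge |
|---|---|
| dusk | 17.5 % |
| spring | 10.3 % |
| winter | 6.29 % |
| midnight | 3.83 % |
| dawn | 2.33 % |

The slope lies above minus 1, so the reckoned amount rises along the row. Do not touch the partner charge: both earlier runs hold it at 0.275 M, and the slope is read with it fixed.

The forecast gives 0.015 M, 0.035 M, 0.06 M, 0.075 M and 0.08 M, shape rises all the way, on the ground that “At high substrate, partner limits the amount”.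

The flasks give 0.0162 M, 0.0336 M, 0.0365 M, 0.0350 M and 0.0347 M, shape rises, then falls.

    substrate ⇌ open intermediate (K = 2.20, k = 0.0822 s⁻¹)
    partner → second intermediate (k = 0.00931 s⁻¹)
    open intermediate + second intermediate → target (k = 0.0613 L mol⁻¹ s⁻¹)
    target ⇌ isomer of the product (K = 7.21, k = 0.00977 s⁻¹)

In dawn, partner, the limiting reagent, stands at 0.12 % of its own charge at 12.0 min, with target at 1.74 % of the substrate charged. From midnight to dawn the share slope is −1.01, the constant-amount value. From dusk to spring it is −0.00979.

All runs are simulated with made-up constants.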